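The flavone is cut at the C2–C1′ bond between the pyranone C ring and the B ring. In a 3-methoxychromone the OMe blocks C3. C2–H then sits on an sp2 carbon between O1 and the C3 oxygen, vinylogous to C4=O, and is the one acidic C–H. A hindered zinc amide metalates it, and in the same pot a Negishi coupling with 4-iodo-2,6-diprenylphenol delivers the whole skeleton with every carbon and oxygen in place. The iodine at C1′, para to the 4′-OH, first blocks the para position during the double ortho-prenylation. The precursor is a C2-unsubstituted chromone built from 2-methoxyresorcinol by C–H borylation/oxidation, ortho-acylation and one-carbon annulation.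

Key step: step 6

Remark: the target has no stereocentre and no stereogenic double bond (each prenyl alkene ends in two methyl groups), so it is achiral and no step has to set configuration.

Step 1
Reactants: 1 2-methoxyresorcinol
Product: 2 2-methoxy-1,3-bis(methoxymethoxy)benzene
Conditions: MOMCl (2.4 equiv), K2CO3 (2.5 equiv), acetone, 0 °C to rt
Reagents that add atoms: chloromethyl methyl ether (MOMCl) COCCl
Why: Double O-alkylation of the phenoxides with the α-chloro ether (Williamson-type acetal protection) masks the future C5 and C7 oxygens as small, base-stable MOM ethers that offer no competing arene C–H in the next step.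

Step 2
Reactants: 2 2-methoxy-1,3-bis(methoxymethoxy)benzene
Product: 4 4-methoxy-3,5-bis(methoxymethoxy)phenol, via aryl pinacol boronate 3 (not isolated)
Conditions: [Ir(OMe)(cod)]2 (1.5 mol%), dtbpy (3 mol%), B2pin2 (0.55 equiv), THF, 80 °C; then 30% H2O2, 1 M NaOH (1 equiv), 0 °C; aq NH4Cl
Reagents that add atoms: bis(pinacolato)diboron CC1(C)OB(OC1(C)C)B1OC(C)(C)C(C)(C)O1 (boryl group of 3 only); hydrogen peroxide OO (phenol oxygen of 4)
Why: Sterically controlled Ir-catalysed aromatic C–H borylation of a 1,2,3-trisubstituted benzene can only take the C5–H that has no ortho neighbour, and basic peroxide oxidation of the C–B bond (1,2-aryl shift from boron to oxygen) turns it in the same pot into the one free phenol, the future O1.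

Step 3
Reactants: 4 4-methoxy-3,5-bis(methoxymethoxy)phenol
Product: 6 1-[6-hydroxy-3-methoxy-2,4-bis(methoxymethoxy)phenyl]-2-methoxyethan-1-one, via aryloxymagnesium bromide 5 (not isolated)
Conditions: EtMgBr (1.0 equiv), Et2O/toluene, 0 °C, Et2O stripped off; MeOCH2COCl (1.0 equiv), toluene, 0 °C to rt; aq NH4Cl
Reagents that add atoms: ethylmagnesium bromide CC[Mg]Br (Mg and Br of 5 only); methoxyacetyl chloride COCC(=O)Cl
Why: Ortho-specific C-acylation of an aryloxymagnesium halide in a non-coordinating solvent, in which the acyl chloride binds to the magnesium on the phenolate oxygen and is delivered to the adjacent, highly nucleophilic ring carbon (the two ortho sites are equivalent, para is blocked by OMe), while the absence of a protic or strong Lewis acid spares the MOM groups.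

Step 4
Reactants: 6 1-[6-hydroxy-3-methoxy-2,4-bis(methoxymethoxy)phenyl]-2-methoxyethan-1-one
Product: 8 3,6-dimethoxy-5,7-bis(methoxymethoxy)-4H-chromen-4-one, via enaminone 7 (not isolated)
Conditions: DMF-DMA (3 equiv), toluene, 100 °C; concentrate; silica gel, CH2Cl2, rt
Reagents that add atoms: N,N-dimethylformamide dimethyl acetal (DMF-DMA) COC(OC)N(C)C
Why: Enaminone formation at the activated OCH2C=O methylene with the formamide acetal, then mildly acid-promoted oxa-Michael addition/elimination of dimethylamine by the only free phenol (the enaminone route to C2-unsubstituted chromones), closes the pyranone so that the ring methoxy group can only end up at C6.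

Step 5
Reactants: 9 4-iodophenol
Product: 10 4-iodo-2,6-bis(3-methylbut-2-en-1-yl)phenol
Conditions: prenyl bromide (2.2 equiv), KOH (2.2 equiv), H2O, rt
Reagents that add atoms: prenyl bromide (1-bromo-3-methylbut-2-ene) CC(C)=CCBr
Why: Double ortho C-alkylation of a phenoxide with an allylic bromide in water, where hydrogen bonding shields the oxygen and favours attack through carbon; iodine occupies the para carbon so only the two ortho positions can be prenylated, and SN2 attack at the primary carbon keeps the 3,3-dimethylallyl connectivity.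

Step 6
Reactants: 8 3,6-dimethoxy-5,7-bis(methoxymethoxy)-4H-chromen-4-one; 10 4-iodo-2,6-bis(3-methylbut-2-en-1-yl)phenol
Product: 12 2-[4-hydroxy-3,5-bis(3-methylbut-2-en-1-yl)phenyl]-3,6-dimethoxy-5,7-bis(methoxymethoxy)-4H-chromen-4-one, via chromon-2-ylzinc chloride 11 (not isolated)
Conditions: 8, TMPZnCl·LiCl (1.2 equiv), THF, 25 °C; the solution of 11 is added slowly to 10 (0.9 equiv), Pd(OAc)2 (2 mol%), SPhos (4 mol%), THF, 25 to 50 °C; aq NH4Cl
Reagents that add atoms: TMPZnCl·LiCl CC1(C)CCCC(C)(C)N1[Zn]Cl.[Li+].[Cl-] (Zn and Cl of 11 only, no atom in 12)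
Why: The hindered amide base removes C2–H of the pyranone ring of 8, which lies on an sp2 carbon between O1 and the C3–OMe oxygen and is vinylogously acidified by C4=O, to give the C2–zinc reagent 11; Pd(0) inserts into the C1′–I bond of 10, and transmetalation followed by reductive elimination forms C2–C1′. The closest known reaction type is the C–H zincation/Negishi cross-coupling of chromones at C2 that gives flavones. No ring is closed and no stereocentre is created. Site selectivity (C2–H against C8–H, which is flanked by O1 and the 7-OMOM group) is secured by the much higher acidity of the pyranone C–H toward a mild zinc amide, by coordination of the base to the C3 methoxy oxygen and by the OMe block at C3, which also excludes the ring opening open to C3-metalated chromones. The free 4′-OH, shielded by two ortho prenyl groups, should be tolerated because sp2 zinc halides are protonated by phenols more slowly than they transmetalate to an SPhos-ligated arylpalladium(II) species when the zinc reagent is added slowly. The trisubstituted prenyl alkenes sit meta to the C–Pd bond and out of reach for Heck cyclisation, and the MOM ethers, the ketone and the methyl ethers are inert to the zinc reagent.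

Step 7
Reactants: 12 2-[4-hydroxy-3,5-bis(3-methylbut-2-en-1-yl)phenyl]-3,6-dimethoxy-5,7-bis(methoxymethoxy)-4H-chromen-4-one
Product: 13 5,7-dihydroxy-2-[4-hydroxy-3,5-bis(3-methylbut-2-en-1-yl)phenyl]-3,6-dimethoxy-4H-chromen-4-one (target)
Conditions: conc. HCl (cat.), MeOH/THF, 40 °C
Reagents that add atoms: none
Why: Acid-catalysed acetal exchange (MOM methanolysis) frees the 5- and 7-OH, and dilute acid at mild temperature stays below what is needed for addition of the 4′-OH to the prenyl alkenes or for cleavage of the methyl ethers.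

Compound list
1 | 2-methoxyresorcinol (2-methoxybenzene-1,3-diol) | COc1c(O)cccc1O | starting material
2 | 2-methoxy-1,3-bis(methoxymethoxy)benzene | COCOc1cccc(OCOC)c1OC | intermediate
3 | 2-[4-methoxy-3,5-bis(methoxymethoxy)phenyl]-4,4,5,5-tetramethyl-1,3,2-dioxaborolane | COCOc1cc(B2OC(C)(C)C(C)(C)O2)cc(OCOC)c1OC | intermediate
4 | 4-methoxy-3,5-bis(methoxymethoxy)phenol | COCOc1cc(O)cc(OCOC)c1OC | intermediate
5 | bromomagnesium 4-methoxy-3,5-bis(methoxymethoxy)phenolate | COCOc1cc(O[Mg]Br)cc(OCOC)c1OC | intermediate
6 | 1-[6-hydroxy-3-methoxy-2,4-bis(methoxymethoxy)phenyl]-2-methoxyethan-1-one | COCC(=O)c1c(O)cc(OCOC)c(OC)c1OCOC | intermediate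
7 | 3-(dimethylamino)-1-[6-hydroxy-3-methoxy-2,4-bis(methoxymethoxy)phenyl]-2-methoxyprop-2-en-1-one (alkene geometry not defined, lost on cyclisation) | COCOc1cc(O)c(C(=O)C(OC)=CN(C)C)c(OCOC)c1OC | intermediate
8 | 3,6-dimethoxy-5,7-bis(methoxymethoxy)-4H-chromen-4-one | COCOc1cc2occ(OC)c(=O)c2c(OCOC)c1OC | intermediate
9 | 4-iodophenol | Oc1ccc(I)cc1 | starting material
10 | 4-iodo-2,6-bis(3-methylbut-2-en-1-yl)phenol | CC(C)=CCc1cc(I)cc(CC=C(C)C)c1O | intermediate
11 | [3,6-dimethoxy-5,7-bis(methoxymethoxy)-4-oxo-4H-chromen-2-yl]zinc chloride (LiCl complex) | COCOc1cc2oc([Zn]Cl)c(OC)c(=O)c2c(OCOC)c1OC | intermediate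
12 | 2-[4-hydroxy-3,5-bis(3-methylbut-2-en-1-yl)phenyl]-3,6-dimethoxy-5,7-bis(methoxymethoxy)-4H-chromen-4-one | COCOc1cc2oc(-c3cc(CC=C(C)C)c(O)c(CC=C(C)C)c3)c(OC)c(=O)c2c(OCOC)c1OC | intermediate
13 | 5,7-dihydroxy-2-[4-hydroxy-3,5-bis(3-methylbut-2-en-1-yl)phenyl]-3,6-dimethoxy-4H-chromen-4-one | COc1c(O)cc2oc(-c3cc(CC=C(C)C)c(O)c(CC=C(C)C)c3)c(OC)c(=O)c2c1O | target

Total step count: 7
Longest linear sequence: 6 (steps 1, 2, 3, 4, 6, 7)

Steps most likely to fail

1. Step 6 (key step).
- What may go wrong: the C–H zincation of the electron-rich chromone may stall or lose site selectivity through competing metalation at C8–H. The zinc reagent may also be protonated by the phenolic O–H faster than it transmetalates.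
- Fallback, from 6 and 10 back to 12: C2 is brought in already bearing a leaving group, so that neither a C–H metalation nor a basic organometal is needed. Ketone 6 is condensed with CS2 (KOtBu, THF, then cold dilute acid) to 4-hydroxy-3,6-dimethoxy-5,7-bis(methoxymethoxy)-2H-chromene-2-thione F1. MeI/K2CO3 in acetone S-methylates this to 3,6-dimethoxy-5,7-bis(methoxymethoxy)-2-(methylsulfanyl)-4H-chromen-4-one F2. Iodide 10 is converted with B2(OH)4, a Pd/XPhos catalyst and KOAc in EtOH into [4-hydroxy-3,5-bis(3-methylbut-2-en-1-yl)phenyl]boronic acid F3. A Liebeskind–Srogl coupling of F2 with F3 (Pd2(dba)3, tri(2-furyl)phosphine, CuTC, THF, 50 °C) runs without base and tolerates free phenols. It forms the same C2–C1′ bond and gives 12.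

2. Step 3.
- What may go wrong: acylation may go to the phenolate oxygen instead of the ring carbon. Proton exchange between product and unreacted phenolate may stop the conversion early. Magnesium-assisted loss of the MOM group next to the new carbonyl would erase the distinction between the two ortho oxygens.
- Fallback, from 4 back to 6: the oxygen is acylated on purpose (methoxyacetyl chloride, Et3N, DMAP, CH2Cl2, 0 °C) to 4-methoxy-3,5-bis(methoxymethoxy)phenyl 2-methoxyacetate F4. This ester is irradiated (254 nm, MeCN, rt) in a photo-Fries rearrangement. Homolysis of the O–acyl bond and in-cage recombination can only reach the two equivalent ortho carbons, since para carries OMe. The medium is neutral, so the MOM groups stay on.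

3. Step 7.
- What may go wrong: acid-promoted addition of the 4′-OH to a neighbouring prenyl alkene (chroman formation), or hydration of the alkenes, may compete with slow release of the 7-OH.
- Fallback, from 8 and 10 back to 13: the MOM groups are taken off before the prenyl groups arrive and are replaced by base-labile esters. HCl/MeOH converts 8 into 5,7-dihydroxy-3,6-dimethoxy-4H-chromen-4-one F5. Pivaloyl chloride, Et3N and DMAP give 3,6-dimethoxy-4-oxo-4H-chromene-5,7-diyl bis(2,2-dimethylpropanoate) F6. TMPZnCl·LiCl, which tolerates esters, gives [5,7-bis(2,2-dimethylpropanoyloxy)-3,6-dimethoxy-4-oxo-4H-chromen-2-yl]zinc chloride F7. Negishi coupling with 10 as in step 6 gives 2-[4-hydroxy-3,5-bis(3-methylbut-2-en-1-yl)phenyl]-3,6-dimethoxy-4-oxo-4H-chromene-5,7-diyl bis(2,2-dimethylpropanoate) F8. K2CO3 in MeOH at rt then releases 13 without any acid.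

Further compounds
F1 | step 6 | 4-hydroxy-3,6-dimethoxy-5,7-bis(methoxymethoxy)-2H-chromene-2-thione | COCOc1cc2oc(=S)c(OC)c(O)c2c(OCOC)c1OC
F2 | step 6 | 3,6-dimethoxy-5,7-bis(methoxymethoxy)-2-(methylsulfanyl)-4H-chromen-4-one | COCOc1cc2oc(SC)c(OC)c(=O)c2c(OCOC)c1OC
F3 | step 6 | [4-hydroxy-3,5-bis(3-methylbut-2-en-1-yl)phenyl]boronic acid | CC(C)=CCc1cc(B(O)O)cc(CC=C(C)C)c1O
F4 | step 3 | 4-methoxy-3,5-bis(methoxymethoxy)phenyl 2-methoxyacetate | COCC(=O)Oc1cc(OCOC)c(OC)c(OCOC)c1
F5 | step 7 | 5,7-dihydroxy-3,6-dimethoxy-4H-chromen-4-one | COc1c(O)cc2occ(OC)c(=O)c2c1O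
F6 | step 7 | 3,6-dimethoxy-4-oxo-4H-chromene-5,7-diyl bis(2,2-dimethylpropanoate) | COc1c(OC(=O)C(C)(C)C)cc2occ(OC)c(=O)c2c1OC(=O)C(C)(C)C
F7 | step 7 | [5,7-bis(2,2-dimethylpropanoyloxy)-3,6-dimethoxy-4-oxo-4H-chromen-2-yl]zinc chloride | COc1c(OC(=O)C(C)(C)C)cc2oc([Zn]Cl)c(OC)c(=O)c2c1OC(=O)C(C)(C)C
F8 | step 7 | 2-[4-hydroxy-3,5-bis(3-methylbut-2-en-1-yl)phenyl]-3,6-dimethoxy-4-oxo-4H-chromene-5,7-diyl bis(2,2-dimethylpropanoate) | COc1c(OC(=O)C(C)(C)C)cc2oc(-c3cc(CC=C(C)C)c(O)c(CC=C(C)C)c3)c(OC)c(=O)c2c1OC(=O)C(C)(C)C
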